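A direct plan would prepare the ring B α-methoxy β-ketoester A1 by O-benzylation, ester aldol addition and oxidation, fuse it with phloroglucinol A2 at about 240 °C to the 5,7-dihydroxy-3-methoxyflavone A3, brominate C6 and C8 to the dibromide A4, exchange both bromides for methoxide under copper catalysis to give the benzyl-protected pentamethoxyflavone A5, and remove the benzyl group by hydrogenolysis. Its weakest steps would be:
- The thermal fusion of A1 with A2 that closes ring C: an acylketene pathway at 240 °C without close precedent for an α-methoxy ketoester. Pechmann-type closure to the isomeric coumarin and O-acylation would compete, and the benzyl ether would have to survive the melt.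
- The dibromination of A3 and the double methoxylation of A4 to A5 that install the 6- and 8-methoxy groups: two late steps that build no skeleton. The 1,2,4-trioxygenated ring B is itself open to bromination, and hot excess methoxide threatens the pyranone and invites hydrodebromination.
- The aldol addition and oxidation that lead to A1: a redox detour and three linear steps for a simple ketoester.

**Retrosynthetic overview**

- Ring A (C4a, C5, C6, C7, C8, C8a) is hexasubstituted: oxygen at C5, C7 and C8a (OH, OH, O1) alternates with the methoxy carbons C6 and C8. This is the pattern of a folded poly-β-carbonyl chain whose methylene carbons carry OMe.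
- Key disconnection: C4a–C5 (equivalent to C4a–C8a by the symmetry of ring A), a Claisen fold of a 2,4-dimethoxy-3,5,7-trioxo ester stored as 4-hydroxy-2-pyrone 10. The chain comes from methoxyacetate units (C5 to C8), an acetyl unit (C8a, C4a) and an α-methoxycinnamoyl starter (C4, C3, C2, ring B).
- Ring order: ring B is bought, ring A is made by the fold (step 6), and ring C is closed last through O1–C2 by oxidative cyclisation of the chalcone (step 7).
- All five oxygens of ring A are in place before the ring exists, so no finished flavone is halogenated or methoxylated and no high-temperature fusion is needed. The symmetry of ring A removes any regiochemical question in both ring closures.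

Key step: step 6

Remark: the alkene of 9 to 12 is drawn as Z (the expected major isomer); its geometry is erased in step 7, and the target has no stereocentre.

**Step 1**
Reactants: 1 methyl methoxyacetate (2 equiv)
Product: 2 methyl 2,4-dimethoxy-3-oxobutanoate (racemic, enolisable centre)
Conditions: NaH (0.55 equiv), cat. MeOH, THF, 0 → 55 °C; then cold 1 M HCl
Reagents that add atoms: none
Why: Self-Claisen condensation of an α-alkoxy ester, pulled to completion by deprotonation of the β-ketoester product, should deliver in one operation the C5 to C8 segment of ring A with both methoxy groups and the C7 oxygen in place.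

**Step 2**
Reactants: 2 methyl 2,4-dimethoxy-3-oxobutanoate; 3 N-methoxy-N-methylacetamide
Product: 5 4-hydroxy-3,5-dimethoxy-6-methyl-2H-pyran-2-one, via dioxo ester 4 (not isolated)
Conditions: LiN(iPr)2 (2.2 equiv), THF, −78 → 0 °C; 3 (1.05 equiv), −78 → 0 °C; 1 M HCl; crude 4, DBU (1.2 equiv), PhMe, reflux; 1 M HCl
Reagents that add atoms: none
Why: γ-Acylation of the β-ketoester dianion by a Weinreb amide (the stable tetrahedral adduct prevents proton exchange and double addition) adds the acetyl unit that becomes C8a and C4a, and base-mediated lactonisation of the 3,5-dioxo ester onto its own ester group stores the chain as a 4-hydroxy-2-pyrone.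

**Step 3**
Reactants: 6 4-hydroxy-2,5-dimethoxybenzaldehyde
Product: 7 2,5-dimethoxy-4-(methoxymethoxy)benzaldehyde
Conditions: MOMCl (1.3 equiv), K2CO3 (2 equiv), acetone, 0 °C → rt
Reagents that add atoms: chloromethyl methyl ether, COCCl
Why: Williamson-type O-alkylation of the acidic para-formyl phenol; the methoxymethyl acetal tolerates the strong bases of steps 4 to 6 and is removed in the acid stage that ends step 7.

**Step 4**
Reactants: 7 2,5-dimethoxy-4-(methoxymethoxy)benzaldehyde; 8 methyl 2-(dimethoxyphosphoryl)-2-methoxyacetate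
Product: 9 methyl (2Z)-3-[2,5-dimethoxy-4-(methoxymethoxy)phenyl]-2-methoxyprop-2-enoate
Conditions: 8 (1.2 equiv), NaH (1.2 equiv), THF, 0 °C → rt
Reagents that add atoms: none
Why: Horner–Wadsworth–Emmons olefination with an α-methoxy phosphonoacetate should give mainly the (Z)-α-methoxycinnamate (aryl trans to the ester), a non-enolisable acyl donor at the oxidation level of a cinnamoyl starter unit; its geometry is not critical because it is erased in step 7.

**Step 5**
Reactants: 5 4-hydroxy-3,5-dimethoxy-6-methyl-2H-pyran-2-one; 9 methyl (2Z)-3-[2,5-dimethoxy-4-(methoxymethoxy)phenyl]-2-methoxyprop-2-enoate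
Product: 10 6-{(3Z)-4-[2,5-dimethoxy-4-(methoxymethoxy)phenyl]-3-methoxy-2-oxobut-3-en-1-yl}-4-hydroxy-3,5-dimethoxy-2H-pyran-2-one
Conditions: 5 (1.1 equiv), LiN(iPr)2 (3.3 equiv), THF, −78 → −20 °C; 9 (1.0 equiv), −78 → 0 °C; cold 1 M HCl
Reagents that add atoms: none
Why: Claisen-type C-acylation of the 4-hydroxy-6-methyl-2-pyrone dianion at its exocyclic methyl carbon by a non-enolisable ester, the third equivalent of amide base taking up the acidic methylene of the product; the methoxy groups at C3 and C5 of the pyrone exclude ring metalation, and the hard lithium carbanion is expected to attack the ester carbonyl and not the donor-substituted β-carbon.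

**Step 6**
Reactants: 10 6-{(3Z)-4-[2,5-dimethoxy-4-(methoxymethoxy)phenyl]-3-methoxy-2-oxobut-3-en-1-yl}-4-hydroxy-3,5-dimethoxy-2H-pyran-2-one
Product: 12 (2Z)-3-[2,5-dimethoxy-4-(methoxymethoxy)phenyl]-2-methoxy-1-(2,4,6-trihydroxy-3,5-dimethoxyphenyl)prop-2-en-1-one, via trioxo ester 11 (not isolated)
Conditions: Mg(OMe)2 (8 equiv), MeOH, reflux, Ar; then cold 2 M HCl
Reagents that add atoms: none
Why: Methoxide should open the lactone of 10 to the magnesium-chelated methyl 3,5,7-trioxo ester 11, in which the C6 methylene between the C5 and C7 carbonyls (the future C4a) is the carbon nucleophile and the C1 ester carbonyl (the future C5) the electrophile. Ring A closes by a 6-exo-trig Claisen (Dieckmann-type) condensation that forms C4a–C5; loss of methoxide and enolisation of the cyclohexane-1,3,5-trione give the aromatic 2,4,6-trihydroxy-3,5-dimethoxyphenyl ketone irreversibly. The closest known reaction is the Mg(OMe)2-induced conversion of 6-(2-oxoalkyl)-4-hydroxy-2-pyrones and of 3,5,7-trioxo esters into acylphloroglucinols, the laboratory counterpart of the chalcone synthase fold. The selectivity needed is Claisen against aldol folding: the aldol mode (C2 onto the C7 carbonyl) would make C2 quaternary (OMe, CO2Me), cannot aromatise and stays reversible, so the methoxy group at C2 itself channels the chain into the Claisen mode. No stereocentre is formed, and because the new ring is symmetric about the C4a–C7 axis only one product can arise.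

**Step 7**
Reactants: 12 (2Z)-3-[2,5-dimethoxy-4-(methoxymethoxy)phenyl]-2-methoxy-1-(2,4,6-trihydroxy-3,5-dimethoxyphenyl)prop-2-en-1-one
Product: 15 5,7,4'-trihydroxy-3,6,8,2',5'-pentamethoxyflavone, via flavanone 13 (not isolated), via MOM flavone 14 (not isolated)
Conditions: I2 (0.1 equiv), DMSO, 120 °C; then MeOH, 3 M HCl, 60 °C
Reagents that add atoms: none
Why: Iodine/DMSO oxidative cyclisation of a 2'-hydroxychalcone (6-endo-trig oxa-Michael closure of O1–C2 to flavanone 13, α-iodination and loss of HI, DMSO returning HI to iodine) should give MOM flavone 14, both ortho hydroxyls of the symmetric ring A leading to the same product and ring A offering no free CH to iodine; the acid stage then cleaves the MOM acetal, so that any MOM lost earlier converges on the target.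

**Compound list**
1 | methyl methoxyacetate | COCC(=O)OC | starting material
2 | methyl 2,4-dimethoxy-3-oxobutanoate (racemic, enolisable centre) | COCC(=O)C(OC)C(=O)OC | intermediate
3 | N-methoxy-N-methylacetamide | CC(=O)N(C)OC | starting material
4 | methyl 2,4-dimethoxy-3,5-dioxohexanoate (enolisable centres, no stereodescriptors) | CC(=O)C(OC)C(=O)C(OC)C(=O)OC | intermediate (not isolated)
5 | 4-hydroxy-3,5-dimethoxy-6-methyl-2H-pyran-2-one | Cc1oc(=O)c(OC)c(O)c1OC | intermediate
6 | 4-hydroxy-2,5-dimethoxybenzaldehyde | COc1cc(C=O)c(OC)cc1O | starting material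
7 | 2,5-dimethoxy-4-(methoxymethoxy)benzaldehyde | COCOc1cc(OC)c(C=O)cc1OC | intermediate
8 | methyl 2-(dimethoxyphosphoryl)-2-methoxyacetate | COC(C(=O)OC)P(=O)(OC)OC | starting material
9 | methyl (2Z)-3-[2,5-dimethoxy-4-(methoxymethoxy)phenyl]-2-methoxyprop-2-enoate | CO/C(C(=O)OC)=C\c1cc(OC)c(OCOC)cc1OC | intermediate
10 | 6-{(3Z)-4-[2,5-dimethoxy-4-(methoxymethoxy)phenyl]-3-methoxy-2-oxobut-3-en-1-yl}-4-hydroxy-3,5-dimethoxy-2H-pyran-2-one | CO/C(=C\c1cc(OC)c(OCOC)cc1OC)C(=O)Cc1oc(=O)c(OC)c(O)c1OC | intermediate
11 | methyl (8Z)-9-[2,5-dimethoxy-4-(methoxymethoxy)phenyl]-2,4,8-trimethoxy-3,5,7-trioxonon-8-enoate (enolisable centres, no stereodescriptors) | CO/C(=C\c1cc(OC)c(OCOC)cc1OC)C(=O)CC(=O)C(OC)C(=O)C(OC)C(=O)OC | intermediate (not isolated)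
12 | (2Z)-3-[2,5-dimethoxy-4-(methoxymethoxy)phenyl]-2-methoxy-1-(2,4,6-trihydroxy-3,5-dimethoxyphenyl)prop-2-en-1-one | CO/C(=C\c1cc(OC)c(OCOC)cc1OC)C(=O)c1c(O)c(OC)c(O)c(OC)c1O | intermediate
13 | 2-[2,5-dimethoxy-4-(methoxymethoxy)phenyl]-5,7-dihydroxy-3,6,8-trimethoxy-2,3-dihydro-4H-chromen-4-one (racemic, relative configuration not assigned, both centres erased in the same step) | COCOc1cc(OC)c(C2Oc3c(OC)c(O)c(OC)c(O)c3C(=O)C2OC)cc1OC | intermediate (not isolated)
14 | 2-[2,5-dimethoxy-4-(methoxymethoxy)phenyl]-5,7-dihydroxy-3,6,8-trimethoxy-4H-chromen-4-one | COCOc1cc(OC)c(-c2oc3c(OC)c(O)c(OC)c(O)c3c(=O)c2OC)cc1OC | intermediate (not isolated)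
15 | 5,7,4'-trihydroxy-3,6,8,2',5'-pentamethoxyflavone (achiral) | COc1cc(-c2oc3c(OC)c(O)c(OC)c(O)c3c(=O)c2OC)c(OC)cc1O | target

**Step count and risks**

Total step count: 7. Longest linear sequence: 5 steps (steps 1, 2, 5, 6, 7, or equally steps 3, 4, 5, 6, 7).

Steps most likely to fail:

Step 6 (key step). The slow Claisen closure could be outrun by diversion of the opened chain at its styryl ketone: reversible oxygen or carbon Michael closure onto the β-carbon, addition of methoxide, or retro-Claisen loss of the cinnamoyl unit. The fallback folds the chain before the cinnamoyl unit is attached. It sets out from 5: the dianion of 5 (LiN(iPr)2, THF) would be acylated with methyl methoxyacetate 1 to 4-hydroxy-3,5-dimethoxy-6-(3-methoxy-2-oxopropyl)-2H-pyran-2-one F1. Mg(OMe)2 in MeOH would open F1 to methyl 2,4,8-trimethoxy-3,5,7-trioxooctanoate F2 and fold it to 2-methoxy-1-(2,4,6-trihydroxy-3,5-dimethoxyphenyl)ethan-1-one F3, which carries no Michael acceptor. Claisen–Schmidt condensation of F3 with aldehyde 7 (aq. KOH, EtOH) would then form the C2–C3 bond and return to the route at chalcone 12.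

Step 5. The delocalised carbanion could add to the β-carbon of the cinnamate (1,4-addition), or the donor-deactivated ester carbonyl could react so slowly that proton transfer wins. The fallback replaces the acylation by aldol addition and oxidation. It sets out from 9: reduction (iBu2AlH, CH2Cl2, −78 °C) would give (2Z)-3-[2,5-dimethoxy-4-(methoxymethoxy)phenyl]-2-methoxyprop-2-en-1-ol F4, and oxidation (MnO2, CH2Cl2) the enal (2Z)-3-[2,5-dimethoxy-4-(methoxymethoxy)phenyl]-2-methoxyprop-2-enal F5. The dianion of 5 should add 1,2 to the aldehyde to give racemic 6-{(3Z)-4-[2,5-dimethoxy-4-(methoxymethoxy)phenyl]-2-hydroxy-3-methoxybut-3-en-1-yl}-4-hydroxy-3,5-dimethoxy-2H-pyran-2-one F6. Oxidation of this allylic alcohol (MnO2) returns to the route at ketone 10.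

Step 2. Formation of the dianion of the doubly methoxylated ketoester could be incomplete, or proton exchange and O-acylation could give mixtures. The fallback is a neutral Mukaiyama-type acylation. It sets out from 2: silylation (Me3SiCl, Et3N) would give methyl 2,4-dimethoxy-3-[(trimethylsilyl)oxy]but-2-enoate F7, and a second silylation (LiN(iPr)2, Me3SiCl, THF, −78 °C) 1,2,4-trimethoxy-1,3-bis[(trimethylsilyl)oxy]buta-1,3-diene F8. This diene should react with acetyl chloride at its terminal carbon (CH2Cl2, −78 → 20 °C, aqueous work-up) and return to the route at dioxo ester 4, which is lactonised to 5 as in step 2.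

**Further compounds**
F1 | step 6 | 4-hydroxy-3,5-dimethoxy-6-(3-methoxy-2-oxopropyl)-2H-pyran-2-one | COCC(=O)Cc1oc(=O)c(OC)c(O)c1OC
F2 | step 6 | methyl 2,4,8-trimethoxy-3,5,7-trioxooctanoate (enolisable centres, no stereodescriptors) | COCC(=O)CC(=O)C(OC)C(=O)C(OC)C(=O)OC
F3 | step 6 | 2-methoxy-1-(2,4,6-trihydroxy-3,5-dimethoxyphenyl)ethan-1-one | COCC(=O)c1c(O)c(OC)c(O)c(OC)c1O
F4 | step 5 | (2Z)-3-[2,5-dimethoxy-4-(methoxymethoxy)phenyl]-2-methoxyprop-2-en-1-ol | CO/C(CO)=C\c1cc(OC)c(OCOC)cc1OC
F5 | step 5 | (2Z)-3-[2,5-dimethoxy-4-(methoxymethoxy)phenyl]-2-methoxyprop-2-enal | CO/C(C=O)=C\c1cc(OC)c(OCOC)cc1OC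
F6 | step 5 | 6-{(3Z)-4-[2,5-dimethoxy-4-(methoxymethoxy)phenyl]-2-hydroxy-3-methoxybut-3-en-1-yl}-4-hydroxy-3,5-dimethoxy-2H-pyran-2-one (racemic) | CO/C(=C\c1cc(OC)c(OCOC)cc1OC)C(O)Cc1oc(=O)c(OC)c(O)c1OC
F7 | step 2 | methyl 2,4-dimethoxy-3-[(trimethylsilyl)oxy]but-2-enoate (geometry not assigned) | COCC(O[Si](C)(C)C)=C(OC)C(=O)OC
F8 | step 2 | 1,2,4-trimethoxy-1,3-bis[(trimethylsilyl)oxy]buta-1,3-diene (geometry not assigned) | COC=C(O[Si](C)(C)C)C(OC)=C(OC)O[Si](C)(C)C
A1 | direct plan | methyl 3-[4-(benzyloxy)-2,5-dimethoxyphenyl]-2-methoxy-3-oxopropanoate (racemic, enolisable centre) | COC(C(=O)OC)C(=O)c1cc(OC)c(OCc2ccccc2)cc1OC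
A2 | direct plan | phloroglucinol (benzene-1,3,5-triol) | Oc1cc(O)cc(O)c1
A3 | direct plan | 2-[4-(benzyloxy)-2,5-dimethoxyphenyl]-5,7-dihydroxy-3-methoxy-4H-chromen-4-one | COc1cc(-c2oc3cc(O)cc(O)c3c(=O)c2OC)c(OC)cc1OCc1ccccc1
A4 | direct plan | 2-[4-(benzyloxy)-2,5-dimethoxyphenyl]-6,8-dibromo-5,7-dihydroxy-3-methoxy-4H-chromen-4-one | COc1cc(-c2oc3c(Br)c(O)c(Br)c(O)c3c(=O)c2OC)c(OC)cc1OCc1ccccc1
A5 | direct plan | 2-[4-(benzyloxy)-2,5-dimethoxyphenyl]-5,7-dihydroxy-3,6,8-trimethoxy-4H-chromen-4-one | COc1cc(-c2oc3c(OC)c(O)c(OC)c(O)c3c(=O)c2OC)c(OC)cc1OCc1ccccc1
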